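## Retrosynthetic overview

1. Target ⇐ its allyl analogue; the (E)-enyne is added last by cross-metathesis with crotonaldehyde and Colvin alkyne homologation.
2. Key step: the 2,8-dioxabicyclo[5.2.1]decane ⇐ a 2,2'-bis(tetrahydrofuran) C7 alcohol. Activation at C7 lets the ring B oxygen close onto C7 (tricyclic oxonium ion) and bromide cuts the C10–O bond, so C7–O, C10–Br and the oxocane arise together, each centre by inversion. This replaces the usual oxocene ring-closing metathesis plus transannular bromoetherification.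
3. Ring A ⇐ methyl ketone on ring B + (S)-2-chloropent-4-enal: chlorohydrin aldol, 1,3-syn reduction, epoxide, 5-endo closure.
4. Ring B ⇐ 3,3-dimethoxybutan-2-one + (S)-2-chlorobutanal: chlorohydrin aldol, 1,3-anti reduction, SN2 closure, bromination with inversion. Both chloroaldehydes come from L-amino acids; no protecting groups.
5. Ring order: ring B (tetrahydrofuran), then ring A (tetrahydrofuran), then the eight-membered ring by ring expansion of ring B.

Assumption: the target is taken exactly as drawn; atoms are labelled by the C15 acetogenin chain (C1≡C2–C3=C4–C5–C6…C15, ethers C6–O–C9 and C7–O–C13, Br on C10 and C12), in which it is (3E,6S,7S,9S,10S,12S,13R).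

## Route

Step 1
Reactants: 1 (S)-2-aminobutanoic acid
Product: 2 (S)-2-chlorobutanoic acid
Conditions: NaNO2, 5 M HCl, 0 to 23 °C
Reagents that add atoms: hydrogen chloride, Cl
Why: Diazotisation–chlorination of an α-amino acid (halodeamination) runs through an α-lactone that chloride reopens, so the future C13 centre is kept as (S) by double inversion.

Step 2
Reactants: 2 (S)-2-chlorobutanoic acid
Product: 3 (S)-2-chlorobutan-1-ol
Conditions: LiAlH4, Et2O, 0 °C; then H2O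
Reagents that add atoms: none
Why: Hydride reduction of the carboxylic acid at 0 °C leaves the secondary chloride and its configuration untouched.

Step 3
Reactants: 3 (S)-2-chlorobutan-1-ol
Product: 4 (S)-2-chlorobutanal
Conditions: Dess–Martin periodinane, CH2Cl2, 0 to 23 °C; used at once as a solution
Reagents that add atoms: none
Why: Dess–Martin oxidation is fast and non-basic, which avoids enolisation and racemisation of the α-chloro aldehyde.

Step 4
Reactants: 5 3,3-dimethoxybutan-2-one; 4 (S)-2-chlorobutanal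
Product: 7 (5R,6S)-6-chloro-5-hydroxy-2,2-dimethoxyoctan-3-one, via lithium enolate 6 (not isolated)
Conditions: LiN(i-Pr)2, THF, −78 °C; then 4, −78 °C; AcOH quench
Reagents that add atoms: none
Why: Lithium-enolate aldol addition to the α-chloro aldehyde follows the Cornforth model, the enolate adding anti to C–Cl to give the 1,2-anti chlorohydrin (C12 R beside C13 S).

Step 5
Reactants: 7 (5R,6S)-6-chloro-5-hydroxy-2,2-dimethoxyoctan-3-one
Product: 9 (3R,5R,6S)-6-chloro-2,2-dimethoxyoctane-3,5-diol, via alkoxyborohydride adduct 8 (not isolated)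
Conditions: Me4NBH(OAc)3, MeCN/AcOH 1:1, −35 °C
Reagents that add atoms: none
Why: Evans–Saksena reduction delivers hydride intramolecularly from the C12-bound borohydride through a chair transition state, setting C10 as (R), 1,3-anti to C12.

Step 6
Reactants: 9 (3R,5R,6S)-6-chloro-2,2-dimethoxyoctane-3,5-diol
Product: 10 (2R,3R,5R)-5-(1,1-dimethoxyethyl)-2-ethyloxolan-3-ol
Conditions: AgOSO2CF3, Ag2O, THF, 23 to 50 °C
Reagents that add atoms: none
Why: Silver-assisted 5-exo-tet Williamson-type etherification has the C10 hydroxyl displace the C13 chloride with inversion (S to R), giving all-cis ring B with the C12 hydroxyl cis to ethyl.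

Step 7
Reactants: 10 (2R,3R,5R)-5-(1,1-dimethoxyethyl)-2-ethyloxolan-3-ol
Product: 11 (2R,3S,5R)-3-bromo-5-(1,1-dimethoxyethyl)-2-ethyloxolane
Conditions: CBr4, P(n-C8H17)3, toluene, 70 °C
Reagents that add atoms: carbon tetrabromide, BrC(Br)(Br)Br
Why: Appel bromination has bromide attack the alkoxyphosphonium ion from the open face, inverting C12 (R to S) so that bromine ends trans to ethyl.

Step 8
Reactants: 11 (2R,3S,5R)-3-bromo-5-(1,1-dimethoxyethyl)-2-ethyloxolane
Product: 12 1-[(2R,4S,5R)-4-bromo-5-ethyloxolan-2-yl]ethan-1-one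
Conditions: CF3CO2H, H2O, CH2Cl2, 0 to 23 °C
Reagents that add atoms: water, O
Why: Acid-catalysed ketal hydrolysis unmasks the methyl ketone, and the short cold exposure avoids epimerising C10 next to the new carbonyl.

Step 9
Reactants: 13 (S)-2-aminopent-4-enoic acid
Product: 14 (S)-2-chloropent-4-enoic acid
Conditions: NaNO2, 5 M HCl, 0 to 23 °C
Reagents that add atoms: hydrogen chloride, Cl
Why: The same halodeamination through an α-lactone gives net retention, fixing the future C6 centre as (S).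

Step 10
Reactants: 14 (S)-2-chloropent-4-enoic acid
Product: 15 (S)-2-chloropent-4-en-1-ol
Conditions: LiAlH4, Et2O, 0 °C; then H2O
Reagents that add atoms: none
Why: Hydride reduction of the acid spares the secondary chloride, the isolated alkene and the stereocentre.

Step 11
Reactants: 15 (S)-2-chloropent-4-en-1-ol
Product: 16 (S)-2-chloropent-4-enal
Conditions: Dess–Martin periodinane, CH2Cl2, 0 to 23 °C; used at once as a solution
Reagents that add atoms: none
Why: Dess–Martin oxidation gives the α-chloro aldehyde without base, so the C6 centre is not racemised.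

Step 12
Reactants: 12 1-[(2R,4S,5R)-4-bromo-5-ethyloxolan-2-yl]ethan-1-one; 16 (S)-2-chloropent-4-enal
Product: 18 (3R,4S)-1-[(2R,4S,5R)-4-bromo-5-ethyloxolan-2-yl]-4-chloro-3-hydroxyhept-6-en-1-one, via lithium enolate 17 (not isolated)
Conditions: LiN(i-Pr)2, THF, −78 °C; then 16, −78 °C; AcOH quench
Reagents that add atoms: none
Why: Kinetic deprotonation takes the methyl group, not the hindered C10–H, and the Cornforth-controlled aldol addition gives the 1,2-anti chlorohydrin (C7 R beside C6 S).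

Step 13
Reactants: 18 (3R,4S)-1-[(2R,4S,5R)-4-bromo-5-ethyloxolan-2-yl]-4-chloro-3-hydroxyhept-6-en-1-one
Product: 20 (1S,3R,4S)-1-[(2R,4S,5R)-4-bromo-5-ethyloxolan-2-yl]-4-chlorohept-6-ene-1,3-diol, via diethylboron chelate 19 (not isolated)
Conditions: Et2BOMe, THF/MeOH 4:1, −78 °C; NaBH4; MeOH co-evaporation
Reagents that add atoms: none
Why: Narasaka–Prasad reduction has external hydride attack the six-membered boron chelate axially, setting C9 as (S), 1,3-syn to C7 and erythro to C10.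

Step 14
Reactants: 20 (1S,3R,4S)-1-[(2R,4S,5R)-4-bromo-5-ethyloxolan-2-yl]-4-chlorohept-6-ene-1,3-diol
Product: 21 (1S)-1-[(2R,4S,5R)-4-bromo-5-ethyloxolan-2-yl]-2-[(2R,3R)-3-(prop-2-en-1-yl)oxiran-2-yl]ethan-1-ol
Conditions: K2CO3, MeOH, 23 °C
Reagents that add atoms: none
Why: Intramolecular Williamson closure (3-exo-tet) of the anti chlorohydrin inverts C6 and gives the trans-epoxide far faster than 5-exo attack by the C9 alkoxide.

Step 15
Reactants: 21 (1S)-1-[(2R,4S,5R)-4-bromo-5-ethyloxolan-2-yl]-2-[(2R,3R)-3-(prop-2-en-1-yl)oxiran-2-yl]ethan-1-ol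
Product: 22 (2S,3R,5S)-5-[(2R,4S,5R)-4-bromo-5-ethyloxolan-2-yl]-2-(prop-2-en-1-yl)oxolan-3-ol
Conditions: (1S)-(+)-10-camphorsulfonic acid (10 mol %), CH2Cl2, 0 to 23 °C
Reagents that add atoms: none
Why: Acid-catalysed 5-endo epoxide opening of the 3,4-epoxy alcohol inverts C6 a second time, so ring A ends 2,5-cis with the C7 hydroxyl trans to both the allyl group and ring B.

Step 16
Reactants: 22 (2S,3R,5S)-5-[(2R,4S,5R)-4-bromo-5-ethyloxolan-2-yl]-2-(prop-2-en-1-yl)oxolan-3-ol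
Product: 25 (1S,3R,4S,6S,7S,9S)-4,6-dibromo-3-ethyl-9-(prop-2-en-1-yl)-2,8-dioxabicyclo[5.2.1]decane, via ring A triflate 23 (not isolated), via tricyclic oxonium triflate 24 (not isolated)
Conditions: (CF3SO2)2O, 2,6-di-tert-butyl-4-methylpyridine, CH2Cl2, −78 to −40 °C; then Bu4NBr, −78 to 0 °C
Reagents that add atoms: tetrabutylammonium bromide, CCCC[N+](CCCC)(CCCC)CCCC.[Br-]
Why: Proposed new method: the C7 triflate lies anti to the ring B oxygen, which displaces it through a five-membered transition state (inversion at C7) to give a tricyclic trialkyloxonium ion, and bromide then opens the strained [2.2.1] unit by SN2 attack at C10 (inversion) to form the oxocane, with C13 shielded by its β-bromine and ethyl group and C7 the main competing site; the closest known reaction types are ether neighbouring-group participation, halide opening of bicyclic oxonium salts and bromonium-induced ring expansion of tetrahydrofurans to oxocanes.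

Step 17
Reactants: 25 (1S,3R,4S,6S,7S,9S)-4,6-dibromo-3-ethyl-9-(prop-2-en-1-yl)-2,8-dioxabicyclo[5.2.1]decane; 26 (E)-but-2-enal
Product: 27 (2E)-4-[(1S,3R,4S,6S,7S,9S)-4,6-dibromo-3-ethyl-2,8-dioxabicyclo[5.2.1]decan-9-yl]but-2-enal
Conditions: 26 (10 equiv), second-generation Grubbs catalyst RuCl2(=CHPh)(PCy3)(H2IMes) (5 mol %), CH2Cl2, 40 °C
Reagents that add atoms: none
Why: Olefin cross-metathesis of the single terminal alkene with excess crotonaldehyde gives the conjugated (E)-enal under thermodynamic control.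

Step 18
Reactants: 27 (2E)-4-[(1S,3R,4S,6S,7S,9S)-4,6-dibromo-3-ethyl-2,8-dioxabicyclo[5.2.1]decan-9-yl]but-2-enal
Product: 28 (1S,3R,4S,6S,7S,9S)-4,6-dibromo-3-ethyl-9-[(2E)-pent-2-en-4-yn-1-yl]-2,8-dioxabicyclo[5.2.1]decane
Conditions: Me3SiCHN2, LiN(i-Pr)2, THF, −78 to 0 °C
Reagents that add atoms: trimethylsilyldiazomethane, C[Si](C)(C)C=[N+]=[N-]
Why: Colvin rearrangement: the lithiated diazomethane adds 1,2 to the enal, and Peterson elimination, loss of N2 and a 1,2-hydrogen shift give the terminal alkyne without touching the E-alkene or any stereocentre.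

## Compound list

1 | (S)-2-aminobutanoic acid (L-2-aminobutyric acid) | CC[C@H](N)C(=O)O | starting material
2 | (S)-2-chlorobutanoic acid | CC[C@H](Cl)C(=O)O | intermediate
3 | (S)-2-chlorobutan-1-ol | CC[C@H](Cl)CO | intermediate
4 | (S)-2-chlorobutanal | CC[C@H](Cl)C=O | intermediate
5 | 3,3-dimethoxybutan-2-one | CC(=O)C(C)(OC)OC | starting material
6 | lithium 3,3-dimethoxybut-1-en-2-olate (lithium enolate of 5, not isolated) | [Li]OC(=C)C(C)(OC)OC | intermediate
7 | (5R,6S)-6-chloro-5-hydroxy-2,2-dimethoxyoctan-3-one | CC[C@H](Cl)[C@H](O)CC(=O)C(C)(OC)OC | intermediate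
8 | tetramethylammonium diacetoxy(hydrido)borate bound to the C5 oxygen of 7 (not isolated) | CC[C@H](Cl)[C@H](O[BH-](OC(C)=O)OC(C)=O)CC(=O)C(C)(OC)OC.C[N+](C)(C)C | intermediate
9 | (3R,5R,6S)-6-chloro-2,2-dimethoxyoctane-3,5-diol | CC[C@H](Cl)[C@H](O)C[C@@H](O)C(C)(OC)OC | intermediate
10 | (2R,3R,5R)-5-(1,1-dimethoxyethyl)-2-ethyloxolan-3-ol | CC(OC)(OC)[C@H]1C[C@@H](O)[C@@H](CC)O1 | intermediate
11 | (2R,3S,5R)-3-bromo-5-(1,1-dimethoxyethyl)-2-ethyloxolane | CC(OC)(OC)[C@H]1C[C@H](Br)[C@@H](CC)O1 | intermediate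
12 | 1-[(2R,4S,5R)-4-bromo-5-ethyloxolan-2-yl]ethan-1-one | CC(=O)[C@H]1C[C@H](Br)[C@@H](CC)O1 | intermediate
13 | (S)-2-aminopent-4-enoic acid (L-allylglycine) | C=CC[C@H](N)C(=O)O | starting material
14 | (S)-2-chloropent-4-enoic acid | C=CC[C@H](Cl)C(=O)O | intermediate
15 | (S)-2-chloropent-4-en-1-ol | C=CC[C@H](Cl)CO | intermediate
16 | (S)-2-chloropent-4-enal | C=CC[C@H](Cl)C=O | intermediate
17 | lithium 1-[(2R,4S,5R)-4-bromo-5-ethyloxolan-2-yl]ethen-1-olate (lithium enolate of 12, not isolated) | [Li]OC(=C)[C@H]1C[C@H](Br)[C@@H](CC)O1 | intermediate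
18 | (3R,4S)-1-[(2R,4S,5R)-4-bromo-5-ethyloxolan-2-yl]-4-chloro-3-hydroxyhept-6-en-1-one | C=CC[C@H](Cl)[C@H](O)CC(=O)[C@H]1C[C@H](Br)[C@@H](CC)O1 | intermediate
19 | O3-diethylboryl derivative of 18, boron chelated to the ketone (not isolated) | C=CC[C@H](Cl)[C@H](OB(CC)CC)CC(=O)[C@H]1C[C@H](Br)[C@@H](CC)O1 | intermediate
20 | (1S,3R,4S)-1-[(2R,4S,5R)-4-bromo-5-ethyloxolan-2-yl]-4-chlorohept-6-ene-1,3-diol | C=CC[C@H](Cl)[C@H](O)C[C@H](O)[C@H]1C[C@H](Br)[C@@H](CC)O1 | intermediate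
21 | (1S)-1-[(2R,4S,5R)-4-bromo-5-ethyloxolan-2-yl]-2-[(2R,3R)-3-(prop-2-en-1-yl)oxiran-2-yl]ethan-1-ol | C=CC[C@H]1O[C@@H]1C[C@H](O)[C@H]2C[C@H](Br)[C@@H](CC)O2 | intermediate
22 | (2S,3R,5S)-5-[(2R,4S,5R)-4-bromo-5-ethyloxolan-2-yl]-2-(prop-2-en-1-yl)oxolan-3-ol | C=CC[C@@H]1O[C@@H](C[C@H]1O)[C@H]2C[C@H](Br)[C@@H](CC)O2 | intermediate
23 | trifluoromethanesulfonate ester of 22 at the ring A hydroxyl (not isolated) | C=CC[C@@H]1O[C@@H](C[C@H]1OS(=O)(=O)C(F)(F)F)[C@H]2C[C@H](Br)[C@@H](CC)O2 | intermediate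
24 | tricyclic oxonium trifluoromethanesulfonate, ring B oxygen bonded to C7, C10 and C13 (not isolated) | C=CC[C@@H]1O[C@H]2C[C@@H]1[O+]3[C@@H]2C[C@H](Br)[C@H]3CC.[O-]S(=O)(=O)C(F)(F)F | intermediate
25 | (1S,3R,4S,6S,7S,9S)-4,6-dibromo-3-ethyl-9-(prop-2-en-1-yl)-2,8-dioxabicyclo[5.2.1]decane | C=CC[C@@H]1O[C@H]2C[C@@H]1O[C@H](CC)[C@@H](Br)C[C@@H]2Br | intermediate
26 | (E)-but-2-enal (crotonaldehyde) | C/C=C/C=O | starting material
27 | (2E)-4-[(1S,3R,4S,6S,7S,9S)-4,6-dibromo-3-ethyl-2,8-dioxabicyclo[5.2.1]decan-9-yl]but-2-enal | O=C/C=C/C[C@@H]1O[C@H]2C[C@@H]1O[C@H](CC)[C@@H](Br)C[C@@H]2Br | intermediate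
28 | (1S,3R,4S,6S,7S,9S)-4,6-dibromo-3-ethyl-9-[(2E)-pent-2-en-4-yn-1-yl]-2,8-dioxabicyclo[5.2.1]decane | C#C/C=C/C[C@@H]1O[C@H]2C[C@@H]1O[C@H](CC)[C@@H](Br)C[C@@H]2Br | target

## Step count and risks

Total step count: 18.
Longest linear sequence: 15 steps (steps 1–8, then 12–18); steps 9–11 form the side branch that joins at step 12.

The three steps most likely to fail:

**Step 16 (oxonium rearrangement).** Bromide may open the oxonium ion at C7 instead of C10. That returns a bis(tetrahydrofuran) dibromide which cannot be recycled selectively, because its C12 bromide ionises as easily as the C7 bromide. The fallback sets out from 10 and comes back at 25, and it defers the C12 bromine so that a wrong-site product can be recycled: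
- Silylate 10 (t-BuMe2SiCl, imidazole, DMF) to tert-butyl{[(2R,3R,5R)-5-(1,1-dimethoxyethyl)-2-ethyloxolan-3-yl]oxy}dimethylsilane F1.
- Hydrolyse the ketal (pyridinium p-toluenesulfonate, wet acetone) to 1-[(2R,4R,5R)-4-{[tert-butyl(dimethyl)silyl]oxy}-5-ethyloxolan-2-yl]ethan-1-one F2.
- Repeat the operations of steps 12–15 with 16: aldol to (3R,4S)-1-[(2R,4R,5R)-4-{[tert-butyl(dimethyl)silyl]oxy}-5-ethyloxolan-2-yl]-4-chloro-3-hydroxyhept-6-en-1-one F3; syn reduction to (1S,3R,4S)-1-[(2R,4R,5R)-4-{[tert-butyl(dimethyl)silyl]oxy}-5-ethyloxolan-2-yl]-4-chlorohept-6-ene-1,3-diol F4; K2CO3, MeOH to (1S)-1-[(2R,4R,5R)-4-{[tert-butyl(dimethyl)silyl]oxy}-5-ethyloxolan-2-yl]-2-[(2R,3R)-3-(prop-2-en-1-yl)oxiran-2-yl]ethan-1-ol F5; acid-catalysed 5-endo closure to (2S,3R,5S)-5-[(2R,4R,5R)-4-{[tert-butyl(dimethyl)silyl]oxy}-5-ethyloxolan-2-yl]-2-(prop-2-en-1-yl)oxolan-3-ol F6.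
- The triflate/Bu4NBr rearrangement of F6 gives tert-butyl{[(1S,3R,4R,6S,7S,9S)-6-bromo-3-ethyl-9-(prop-2-en-1-yl)-2,8-dioxabicyclo[5.2.1]decan-4-yl]oxy}dimethylsilane F7, together with any product of C7 attack, tert-butyl{[(2R,3R,5R)-5-[(2S,4R,5S)-4-bromo-5-(prop-2-en-1-yl)oxolan-2-yl]-2-ethyloxolan-3-yl]oxy}dimethylsilane F8.
- F8 now holds the only C–Br bond, so AgOSO2CF3 in CH2Cl2 abstracts it with the same ring B oxygen participation and regenerates the oxonium ion; after filtration of AgBr, Bu4NBr is added again, and repeated passes funnel material to F7.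
- Bu4NF in THF then frees (1S,3R,4R,6S,7S,9S)-6-bromo-3-ethyl-9-(prop-2-en-1-yl)-2,8-dioxabicyclo[5.2.1]decan-4-ol F9, and Appel inversion (CBr4, P(n-C8H17)3, toluene, 70 °C) installs the C12 bromine last, giving 25.

**Step 12 (aldol of the ring B methyl ketone).** The lithium enolate must form at the methyl group in the presence of a secondary bromide and an epimerisable C10–H, and as a base it can enolise the racemisable α-chloro aldehyde. The fallback sets out from 12 and comes back at 18 and replaces the basic enolate by a neutral nucleophile. LiN(i-Pr)2 is added to 12 and Me3SiCl in THF at −78 °C (in situ quench) to give trimethyl({1-[(2R,4S,5R)-4-bromo-5-ethyloxolan-2-yl]ethenyl}oxy)silane F10. A Mukaiyama aldol addition of F10 to 16 (BF3·OEt2, CH2Cl2, −78 °C) then goes through an open transition state that still places the nucleophile anti to chlorine, and aqueous work-up gives 18.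

**Step 18 (Colvin homologation).** The lithiated diazomethane is a strong base; γ-deprotonation of the enal at C5 would allow β-elimination of the ring A oxygen, and the secondary bromides are exposed to base. The fallback sets out from 25 and comes back at 28 and builds the enyne by coupling instead:
- Ozonolysis (O3, CH2Cl2, −78 °C; PPh3) gives 2-[(1S,3R,4S,6S,7S,9S)-4,6-dibromo-3-ethyl-2,8-dioxabicyclo[5.2.1]decan-9-yl]acetaldehyde F11.
- Takai olefination (CHI3, CrCl2, THF, 0 °C; unactivated secondary bromides are inert) gives (1S,3R,4S,6S,7S,9S)-4,6-dibromo-3-ethyl-9-[(2E)-3-iodoprop-2-en-1-yl]-2,8-dioxabicyclo[5.2.1]decane F12.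
- Sonogashira coupling with trimethylsilylacetylene (Pd(PPh3)4, CuI, i-Pr2NH, 23 °C) gives trimethyl{(3E)-5-[(1S,3R,4S,6S,7S,9S)-4,6-dibromo-3-ethyl-2,8-dioxabicyclo[5.2.1]decan-9-yl]pent-3-en-1-yn-1-yl}silane F13.
- K2CO3 in MeOH removes silicon to give 28.

## Further compounds

F1 | step 16 | tert-butyl{[(2R,3R,5R)-5-(1,1-dimethoxyethyl)-2-ethyloxolan-3-yl]oxy}dimethylsilane | CC(OC)(OC)[C@H]1C[C@@H](O[Si](C)(C)C(C)(C)C)[C@@H](CC)O1
F2 | step 16 | 1-[(2R,4R,5R)-4-{[tert-butyl(dimethyl)silyl]oxy}-5-ethyloxolan-2-yl]ethan-1-one | CC(=O)[C@H]1C[C@@H](O[Si](C)(C)C(C)(C)C)[C@@H](CC)O1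
F3 | step 16 | (3R,4S)-1-[(2R,4R,5R)-4-{[tert-butyl(dimethyl)silyl]oxy}-5-ethyloxolan-2-yl]-4-chloro-3-hydroxyhept-6-en-1-one | C=CC[C@H](Cl)[C@H](O)CC(=O)[C@H]1C[C@@H](O[Si](C)(C)C(C)(C)C)[C@@H](CC)O1
F4 | step 16 | (1S,3R,4S)-1-[(2R,4R,5R)-4-{[tert-butyl(dimethyl)silyl]oxy}-5-ethyloxolan-2-yl]-4-chlorohept-6-ene-1,3-diol | C=CC[C@H](Cl)[C@H](O)C[C@H](O)[C@H]1C[C@@H](O[Si](C)(C)C(C)(C)C)[C@@H](CC)O1
F5 | step 16 | (1S)-1-[(2R,4R,5R)-4-{[tert-butyl(dimethyl)silyl]oxy}-5-ethyloxolan-2-yl]-2-[(2R,3R)-3-(prop-2-en-1-yl)oxiran-2-yl]ethan-1-ol | C=CC[C@H]1O[C@@H]1C[C@H](O)[C@H]2C[C@@H](O[Si](C)(C)C(C)(C)C)[C@@H](CC)O2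
F6 | step 16 | (2S,3R,5S)-5-[(2R,4R,5R)-4-{[tert-butyl(dimethyl)silyl]oxy}-5-ethyloxolan-2-yl]-2-(prop-2-en-1-yl)oxolan-3-ol | C=CC[C@@H]1O[C@@H](C[C@H]1O)[C@H]2C[C@@H](O[Si](C)(C)C(C)(C)C)[C@@H](CC)O2
F7 | step 16 | tert-butyl{[(1S,3R,4R,6S,7S,9S)-6-bromo-3-ethyl-9-(prop-2-en-1-yl)-2,8-dioxabicyclo[5.2.1]decan-4-yl]oxy}dimethylsilane | C=CC[C@@H]1O[C@H]2C[C@@H]1O[C@H](CC)[C@H](O[Si](C)(C)C(C)(C)C)C[C@@H]2Br
F8 | step 16 | tert-butyl{[(2R,3R,5R)-5-[(2S,4R,5S)-4-bromo-5-(prop-2-en-1-yl)oxolan-2-yl]-2-ethyloxolan-3-yl]oxy}dimethylsilane | C=CC[C@@H]1O[C@@H](C[C@H]1Br)[C@H]2C[C@@H](O[Si](C)(C)C(C)(C)C)[C@@H](CC)O2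
F9 | step 16 | (1S,3R,4R,6S,7S,9S)-6-bromo-3-ethyl-9-(prop-2-en-1-yl)-2,8-dioxabicyclo[5.2.1]decan-4-ol | C=CC[C@@H]1O[C@H]2C[C@@H]1O[C@H](CC)[C@H](O)C[C@@H]2Br
F10 | step 12 | trimethyl({1-[(2R,4S,5R)-4-bromo-5-ethyloxolan-2-yl]ethenyl}oxy)silane | C=C(O[Si](C)(C)C)[C@H]1C[C@H](Br)[C@@H](CC)O1
F11 | step 18 | 2-[(1S,3R,4S,6S,7S,9S)-4,6-dibromo-3-ethyl-2,8-dioxabicyclo[5.2.1]decan-9-yl]acetaldehyde | O=CC[C@@H]1O[C@H]2C[C@@H]1O[C@H](CC)[C@@H](Br)C[C@@H]2Br
F12 | step 18 | (1S,3R,4S,6S,7S,9S)-4,6-dibromo-3-ethyl-9-[(2E)-3-iodoprop-2-en-1-yl]-2,8-dioxabicyclo[5.2.1]decane | I/C=C/C[C@@H]1O[C@H]2C[C@@H]1O[C@H](CC)[C@@H](Br)C[C@@H]2Br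
F13 | step 18 | trimethyl{(3E)-5-[(1S,3R,4S,6S,7S,9S)-4,6-dibromo-3-ethyl-2,8-dioxabicyclo[5.2.1]decan-9-yl]pent-3-en-1-yn-1-yl}silane | C[Si](C)(C)C#C/C=C/C[C@@H]1O[C@H]2C[C@@H]1O[C@H](CC)[C@@H](Br)C[C@@H]2Br
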